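**Assumption:** the `[C@@H]` centre is C2 of the flavanone with the (2S) configuration (the natural series). (2S)-Hesperetin of checked ee and carbonate **5** are taken as purchased.

## Retrosynthetic overview
1. The target is (2S)-hesperetin carrying a prenyl group at C5'. No ring is built: the A/C rings and the C2 stereocentre are bought in (2S)-hesperetin.
2. The C5'–prenyl bond comes from an aromatic Claisen [3,3] shift of a 4'-O-(1,1-dimethylallyl) ether. C3' carries oxygen and C1' is substituted, so C5' is the only terminus.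
3. The allyl group must start on O4', so hesperetin's 4'-O-methyl is used as a regiochemical marker: cap O7 and O3' as nosylates, cleave the methyl, O-allylate, rearrange, re-methylate O4', remove the nosylates.

## Route

**Step 1**
Reactants: **1** (2S)-hesperetin; **2** 2-nitrobenzenesulfonyl chloride (NsCl)
Product: **3** (2S)-hesperetin 7,3'-bis(2-nitrobenzenesulfonate), 5-OH free
Conditions: NsCl (2.1 equiv), Et3N, THF/CH2Cl2, 0 °C
Reagents that add atoms: NsCl, `O=S(=O)(Cl)c1ccccc1[N+](=O)[O-]`
Why: O-sulfonylation of the two non-chelated phenols; the 5-OH is hydrogen-bonded to C4=O and does not react, and the brief cold amine exposure should not open the C ring.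

**Step 2**
Reactants: **3**
Product: **4** (2S)-eriodictyol 7,3'-bis(2-nitrobenzenesulfonate), 4'-OH and 5-OH free
Conditions: BBr3 (4 equiv), CH2Cl2, −78 → 0 °C; MeOH quench, cold aqueous work-up
Reagents that add atoms: none
Why: Lewis-acid aryl methyl ether cleavage (bromide SN2 at CH3); sulfonate esters survive BBr3 and do not migrate between the catechol oxygens, so only O4' is unmasked.

**Step 3**
Reactants: **4**; **5** tert-butyl 2-methylbut-3-en-2-yl carbonate
Product: **6** 4'-O-(2-methylbut-3-en-2-yl) ether of **4**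
Conditions: **5** (1.5 equiv), Pd(PPh3)4 (5 mol %), THF, 0 °C
Reagents that add atoms: **5**, `CC(C)(C)OC(=O)OC(C)(C)C=C`
Why: decarboxylative Tsuji–Trost O-allylation; the phenoxide attacks the π-prenyl-Pd at the tertiary terminus to give the branched ether, and only the 4'-OH is available (5-OH chelated).

**Step 4**
Reactants: **6**
Product: **7** (2S)-5'-prenyleriodictyol 7,3'-bis(2-nitrobenzenesulfonate), 4'-OH free
Conditions: PhMe, 110 °C, sealed tube (Eu(fod)3 10 mol %, CHCl3, 50 °C if sluggish)
Reagents that add atoms: none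
Why: aromatic Claisen [3,3] rearrangement then tautomerisation; the tertiary allyl ether delivers the linear prenyl group to C5', the only open ortho carbon, and the neutral conditions leave C2 untouched.

**Step 5**
Reactants: **7**; **8** trimethylsilyldiazomethane
Product: **9** (2S)-5'-prenylhesperetin 7,3'-bis(2-nitrobenzenesulfonate)
Conditions: TMSCHN2 (2 equiv), PhMe/MeOH 3:1, 0 °C → rt
Reagents that add atoms: TMSCHN2, `C[Si](C)(C)C=[N+]=[N-]` (supplies the CH2 of the new OCH3; third H from MeOH)
Why: diazoalkane O-methylation of the acidic 4'-OH (ortho to the sulfonyloxy group) under neutral conditions; the chelated 5-OH is left alone and no base is present to open the flavanone.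

**Step 6**
Reactants: **9**
Product: **10** target, (2S)-5,7-dihydroxy-2-[3-hydroxy-4-methoxy-5-(3-methylbut-2-enyl)phenyl]chroman-4-one
Conditions: PhSH (3 equiv), K2CO3 (3 equiv), MeCN, 0 °C → rt (degassed, dark); pH 4 buffer work-up
Reagents that add atoms: none
Why: Fukuyama-type de-nosylation (thiolate SNAr at the nitroarene ipso carbon, loss of SO2); the 7-O-Ns should cleave first, and the resulting 7-phenoxide deactivates C4=O toward retro-oxa-Michael opening, protecting C2.

## Compound list
1 | (2S)-hesperetin | `COc1ccc([C@@H]2CC(=O)c3c(O)cc(O)cc3O2)cc1O` | starting material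
2 | 2-nitrobenzenesulfonyl chloride | `O=S(=O)(Cl)c1ccccc1[N+](=O)[O-]` | starting material
3 | (2S)-hesperetin 7,3'-bis-O-Ns | `COc1ccc([C@@H]2CC(=O)c3c(O)cc(OS(=O)(=O)c4ccccc4[N+](=O)[O-])cc3O2)cc1OS(=O)(=O)c1ccccc1[N+](=O)[O-]` | intermediate
4 | (2S)-eriodictyol 7,3'-bis-O-Ns | `Oc1ccc([C@@H]2CC(=O)c3c(O)cc(OS(=O)(=O)c4ccccc4[N+](=O)[O-])cc3O2)cc1OS(=O)(=O)c1ccccc1[N+](=O)[O-]` | intermediate
5 | tert-butyl 2-methylbut-3-en-2-yl carbonate | `CC(C)(C)OC(=O)OC(C)(C)C=C` | starting material
6 | 4'-O-(1,1-dimethylallyl) ether of 4 | `C=CC(C)(C)Oc1ccc([C@@H]2CC(=O)c3c(O)cc(OS(=O)(=O)c4ccccc4[N+](=O)[O-])cc3O2)cc1OS(=O)(=O)c1ccccc1[N+](=O)[O-]` | intermediate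
7 | (2S)-5'-prenyleriodictyol 7,3'-bis-O-Ns | `Oc1c(CC=C(C)C)cc([C@@H]2CC(=O)c3c(O)cc(OS(=O)(=O)c4ccccc4[N+](=O)[O-])cc3O2)cc1OS(=O)(=O)c1ccccc1[N+](=O)[O-]` | intermediate
8 | trimethylsilyldiazomethane | `C[Si](C)(C)C=[N+]=[N-]` | starting material
9 | (2S)-5'-prenylhesperetin 7,3'-bis-O-Ns | `COc1c(CC=C(C)C)cc([C@@H]2CC(=O)c3c(O)cc(OS(=O)(=O)c4ccccc4[N+](=O)[O-])cc3O2)cc1OS(=O)(=O)c1ccccc1[N+](=O)[O-]` | intermediate
10 | (2S)-5,7-dihydroxy-2-[3-hydroxy-4-methoxy-5-prenylphenyl]chroman-4-one | `COc1c(O)cc([C@@H]2CC(=O)c3c(O)cc(O)cc3O2)cc1CC=C(C)C` | target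

## Summary
Total steps: 6. Longest linear sequence: 6.

Steps most likely to fail:
1. **Step 2 (BBr3).** Cleavage next to the electron-poor sulfonate may be slow, and the Lewis acid could open the benzylic C2–O1 bond and erode ee. Fallback: skip ether cleavage by starting from (2S)-eriodictyol; nosylate O7, mono-nosylate the catechol, separate the 3'-O-Ns isomer **4** by chromatography and recycle the 4'-isomer by thiolysis.
2. **Steps 3–4 (tertiary ether and Claisen).** The hindered ether may isomerise to the linear prenyl ether under Pd or lose isoprene on heating instead of rearranging. Fallback: put a plain allyl group on O4' (allyl methyl carbonate, Pd), run the Claisen to the 5'-allyl phenol, methylate, then convert allyl to prenyl by cross-metathesis with 2-methyl-2-butene.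
3. **Step 6 (de-nosylation).** Thiolate and carbonate may partly racemise C2 through the chalcone, or the hindered 3'-O-Ns may cleave slowly. Fallback: change the protecting group from step 1 to a fluoride-labile sulfonate (2-(trimethylsilyl)ethanesulfonyl) so the final unmasking uses buffered TBAF/AcOH instead of base.

Check ee by chiral HPLC after steps 2, 3 and 6.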